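## Structural features

Plakortolide K is a cis-fused bicycle in which a six-membered 1,2-dioxane (O–O, C3, C4, C5, C6) shares its C3–C4 bond with a γ-butyrolactone (C1, C2, C3, C4 and the lactone oxygen on C4). C3 (peroxy methine, R) and C4 (oxygen-bearing quaternary carbon with a methyl group, R) are adjacent and form the ring fusion. C6 (S) is a second fully substituted carbon, one CH2 (C5) away from C4, and carries a methyl group and the unfunctionalized 12-phenyldodecyl chain. The two methyl groups are cis across the dioxane and the chain lies on the face of the lactone oxygen. The O–O bond is the fragile element: it does not survive low-valent metals, phosphines, strong hydride donors or catalytic hydrogenation. The peroxy C3–H and the acidic C2 hydrogens also make the skeleton base-sensitive (Kornblum–DeLaMare cleavage, β-elimination of the peroxide). The real difficulty is to join two tetrasubstituted oxygen-bearing carbons and a peroxy methine with control of configuration while the peroxide is already in the molecule. The key step uses the ring-fusion bond C3–C4: in an open-chain precursor C4 is an enol acetate carbon and C3 is the β-carbon of an acrylate bound to the peroxide oxygen, so a radical at C4 can close the dioxane onto C3 and leave the C2–C1 ester arm placed for lactonization.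

## Logic of the disconnections

23 back to 21 (through 22). The acyl–oxygen bond of the lactone (C1–O on C4) is cut first, because a γ-hydroxy ester whose hydroxyl and ester arm are cis on the dioxane closes to the five-membered lactone unaided. This removes one ring and leaves a monocyclic dioxane whose C4 oxygen is masked as an acetate. The forward step must cleave a tertiary acetate by acyl–oxygen fission under acid, since base would attack the peroxy methine and the C2 hydrogens.

21 back to 20. The ring-fusion bond C3–C4 is cut. It is the only bond shared by both rings and it joins the two adjacent stereocentres. Cutting it opens the dioxane to an acyclic peroxide with a single stereocentre (C6), with C4 as an enol acetate carbon and C3 as the oxygen-bearing acrylate carbon. The forward step must generate a carbon radical at C4 next to an O–O bond, close the six-membered ring faster than any fragmentation, set C3 and C4 cis, and end with hydrogen at C2.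

20 back to 19. The C4–O bond of the enol acetate and the new terminal C–H are cut, the retron of Markovnikov addition of acetic acid to a terminal alkyne. This replaces enolization of a β-peroxy methyl ketone, which would be neither regioselective nor safe towards elimination, by an addition that can only give the 2-acetoxy-1-alkene. The demand is a π-acid catalyst that tolerates a dialkyl peroxide. The step is placed last so that no free hydroperoxide meets the acyl donor.

19 back to 17 and 18. The vinyl C3–O bond is cut, forward a conjugate addition of a hydroperoxide to a propiolate. The whole C1–C3 unit becomes a commercial ester and a tertiary hydroperoxide remains. The demand is mild amine catalysis and E geometry.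

17 back to 13 (through 16, 15 and 14). The bond between C4 and the terminal alkyne carbon is cut (one-carbon homologation of an aldehyde) and the aldehyde is traced to a primary alcohol, which reveals a 3-hydroperoxy alcohol. The hydroperoxide must be masked selectively as a base-stable ketal during oxidation and homologation, and the homologation must not trigger β-elimination of the peroxide.

13 back to 12. The C6–OO bond is cut with the primary oxygen as internal leaving group (perhydrolysis of an oxetane). All earlier intermediates become peroxide-free, and the tertiary peroxy stereocentre becomes a tertiary ether stereocentre of opposite configuration. The demand is substitution at a fully substituted carbon with clean inversion.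

12 back to 8 (through 10 and 9). The oxetane C–O bond at the primary carbon is cut to a 1,3-diol, the diol is traced to a 2,3-epoxy alcohol, and that to an E-allylic alcohol. The tertiary carbinol centre then comes from a catalytic asymmetric epoxidation of known facial sense. The demands are E geometry in 8, hydride delivery to C2 only, and ring closure that leaves the stereocentre untouched.

8 back to 1, 2 and 5 (through 6 and 4). The methyl–carbon and CH2OH–carbon bonds on the alkene are cut (syn carbometalation of a terminal alkyne, then hydroxymethylation), then the propargylic and the benzylic C–C bonds. This leads to an acetylide, a C12 α,ω-dibromide and a phenyl Grignard reagent; the demand is mono-substitution of the dibromide.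

## Other disconnections considered

Alternative 1: The cut is C5–C6 of the dioxane together with the C4–O bond of the lactone. In the forward step the acyclic mixed peroxyketal acid A1, (3R)-3-[(2-methoxy-14-phenyltetradec-3-yn-2-yl)peroxy]-4-methylpent-4-enoic acid, would be ionized with Me3SiOTf or SnCl4. The peroxycarbenium carbon C6 is attacked by the isopropenyl CH2 (six-membered ring, endo to the alkene), and the tertiary C4 cation is captured by the carboxyl group to give the alkynyl peroxy lactone A2. Diimide reduction of the triple bond would then give 23.
- In its favour: both rings form in one step from a convergent precursor. C4 and C6 would both be set from C3, because the C3 arm sits equatorial in the chair, the rod-like alkynyl group is the small substituent that can go axial at C6, and the lactone can only close cis. Cyclization of alkenes onto peroxycarbenium ions is an established reaction type.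
- Against it here: A1 needs an enantiopure secondary allylic hydroperoxide, for which there is no dependable asymmetric entry. The alkynyl group destabilizes the peroxycarbenium ion, so ionization competes with Hock- and Criegee-type O–O cleavage. The C4 cation may lose a proton instead of being captured. The triple bond must be saturated with diimide next to a fully substituted peroxy carbon.
- Comparison: this plan is the better one on step economy, on relative stereocontrol at C6 and on precedent for the ring-forming event. The chosen plan is stronger in its source of absolute configuration (asymmetric epoxidation, then stereospecific perhydrolysis), keeps strong Lewis acids away from the peroxide when the ring forms, and carries a saturated chain from the start.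

Alternative 2: The cut is the C4–O bond of the lactone and the C6–O bond of the peroxide, followed by two C–Hg bonds. In the forward step the hydroperoxy acid A3, (3R)-3-hydroperoxy-4,6-dimethylidene-18-phenyloctadecanoic acid, would be treated with two equivalents of Hg(OAc)2. The carboxyl oxygen closes the lactone at C4 (5-exo) and the hydroperoxide closes the dioxane at C6 (6-exo), giving the bis(acetoxymercuriomethyl) peroxy lactone A4. NaBH4 would then replace both mercury atoms by hydrogen to give 23.
- In its favour: oxymercuration is Markovnikov-specific, so both quaternary C–O bonds form with certain regiochemistry. Peroxymercuration to 1,2-dioxanes and mercury-mediated lactonization are long established. On bonds formed per step and on precedent for the cyclization it is the equal or the better of the chosen plan.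
- Against it here: only C3 is stereogenic in A3. C6 is 1,4 to it and will form without bias, and the lactone closure is not reliably cis, so up to four isomers must be expected where the chosen plan gives two. A3 is a secondary allylic hydroperoxide β to a carboxylic acid, prone to dehydration and hard to obtain as one enantiomer. Demercuration runs through primary alkyl radicals, and the one on the C6 methylene is β to the O–O bond and would displace at oxygen to give an epoxide. Two equivalents of toxic divalent mercury are consumed.
- Comparison: both plans end with a radical next to a peroxide. In the chosen plan that radical is ester-stabilized and can be reduced in the catalytic cycle; here it is an unstabilized primary radical. The chosen plan is longer but fixes C6 absolutely before the rings are made.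

Alternative 3: The cut is the two C–O bonds of the peroxide at C3 and C6. In the forward step the dienoate A5, methyl (3E,5E)-4,6-dimethyl-18-phenyloctadeca-3,5-dienoate, would add photosensitized singlet oxygen suprafacially to give the 3,6-cis dihydrodioxine A6 as the racemate. Markovnikov hydration of C4=C5 on the face of the C3 arm would give 22, which lactonizes.
- In its favour: it is the shortest route to the peroxide, the O–O unit comes from O2 in one step, and the cis relation of the C3 arm and the C6 chain is guaranteed by the cycloaddition. That relative control is better than in the chosen plan, and on step count it is also the better.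
- Against it here: nothing controls absolute configuration, so a resolution is needed. The s-cis conformer of A5 places the C6 methyl group inside the diene, and the many allylic hydrogens make the Schenck ene reaction the likely main path. The later hydration must set C4 cis to the arm; a radical hydration would put a radical at C4 directly β to the ring O–O bond, and an acid hydration threatens the peroxide.
- Comparison: it is structurally the most direct plan, but its two selectivity problems (cycloaddition against ene reaction, hydration at C4) have no obvious solution. In the chosen plan the C4 radical is γ to the peroxide oxygen and the oxygen at C4 is in place before ring closure.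

Key step: step 14

Numbering used in the text: C1 lactone carbonyl, C2 lactone CH2, C3 peroxy CH, C4 methyl and lactone-oxygen carbon, C5 ring CH2, C6 methyl and chain carbon.

Consistency check: the target is (3R,4R,6S) in this numbering, which is 3S,4aR,7aR in fused-ring numbering. Compounds 20, 21 and 23 are mutually consistent as drawn, and the S descriptor of the peroxy carbon is unchanged from 13 to 20 because the branch towards C5 always outranks the alkyl chain.

Assumption: the acid-promoted perhydrolysis of oxetane 12 proceeds with inversion at the tertiary carbon, the normal course for this reaction class. If it proceeded with retention, L-(+)-diethyl tartrate would be used in step 4.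

## Route

Step 1
Reactants: 1 bromobenzene; 2 1,12-dibromododecane
Product: 4 (12-bromododecyl)benzene, via phenylmagnesium bromide 3 (not isolated)
Conditions: 1, Mg, THF, reflux; then added to 2 (3 equiv), Li2CuCl4 (3 mol %), THF, −10 °C → rt
Reagents that add atoms: none
Why: Copper-catalysed cross-coupling of an aryl Grignard reagent with a primary alkyl bromide (Kochi coupling); the excess of 2 limits double arylation and is recovered by distillation.

Step 2
Reactants: 4 (12-bromododecyl)benzene; 5 lithium acetylide–ethylenediamine complex
Product: 6 tetradec-13-yn-1-ylbenzene
Conditions: 5 (1.5 equiv), DMSO, 15 °C → rt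
Reagents that add atoms: none
Why: SN2 alkylation of an acetylide by an unhindered primary bromide in a dipolar aprotic solvent; one operation gives the terminal alkyne with no silyl group to remove.

Step 3
Reactants: 6 tetradec-13-yn-1-ylbenzene
Product: 8 (E)-3-methyl-15-phenylpentadec-2-en-1-ol, via alkenyldimethylalane 7 (not isolated)
Conditions: Me3Al (2.5 equiv), Cp2ZrCl2 (0.25 equiv), CH2Cl2, 0 °C → rt; volatiles removed; n-BuLi, THF/hexane, −78 °C; (CH2O)n, −78 °C → rt
Reagents that add atoms: trimethylaluminium, C[Al](C)C; paraformaldehyde (as formaldehyde), C=O
Why: Negishi zirconium-catalysed carboalumination adds methyl and aluminium syn across the alkyne with methyl on the internal carbon; the alanate formed with n-BuLi is hydroxymethylated with retention, so chain and CH2OH end up trans (E).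

Step 4
Reactants: 8 (E)-3-methyl-15-phenylpentadec-2-en-1-ol
Product: 9 [(2R,3R)-3-methyl-3-(12-phenyldodecyl)oxiran-2-yl]methanol
Conditions: Ti(OiPr)4 (10 mol %), D-(−)-diethyl tartrate (12 mol %), t-BuOOH (2 equiv, in isooctane), 4 Å MS, CH2Cl2, −20 °C
Reagents that add atoms: tert-butyl hydroperoxide, CC(C)(C)OO
Why: Sharpless asymmetric epoxidation; for an E-3,3-disubstituted allylic alcohol the titanium–D-(−)-tartrate catalyst delivers oxygen to the face that gives the (2R,3R) epoxide, the origin of the C6 configuration of the target.

Step 5
Reactants: 9 [(2R,3R)-3-methyl-3-(12-phenyldodecyl)oxiran-2-yl]methanol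
Product: 10 (R)-3-methyl-15-phenylpentadecane-1,3-diol
Conditions: NaAlH2(OCH2CH2OMe)2 (2 equiv), THF, 0 °C → rt
Reagents that add atoms: none
Why: Hydroxyl-directed reductive opening of a 2,3-epoxy alcohol: the aluminate bound to the primary oxygen delivers hydride to C2, away from the fully substituted C3, so the 1,3-diol forms and the C3–O bond and its configuration stay untouched.

Step 6
Reactants: 10 (R)-3-methyl-15-phenylpentadecane-1,3-diol
Product: 12 (R)-2-methyl-2-(12-phenyldodecyl)oxetane, via primary monotosylate 11 (not isolated)
Conditions: n-BuLi (1.0 equiv), THF, 0 °C; TsCl (1.0 equiv), 0 °C → rt; n-BuLi (1.05 equiv), 0 → 45 °C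
Reagents that add atoms: none
Why: Selective sulfonylation of the primary alkoxide, then intramolecular Williamson etherification (4-exo-tet) by the tertiary alkoxide; no bond to the stereocentre is made or broken, so its configuration is retained.

Step 7
Reactants: 12 (R)-2-methyl-2-(12-phenyldodecyl)oxetane
Product: 13 (S)-3-hydroperoxy-3-methyl-15-phenylpentadecan-1-ol
Conditions: H2O2 (anhydrous, in Et2O, 10 equiv), TMSOTf (0.2 equiv), Et2O, −78 → −20 °C
Reagents that add atoms: hydrogen peroxide, OO
Why: Lewis-acid-promoted perhydrolysis of a 2,2-disubstituted oxetane: activation of the ring oxygen and backside attack of H2O2 at the tertiary carbon (SN2-like, through a tight ion pair, driven by release of ring strain) should give the 3-hydroperoxy alcohol with inversion, turning the R carbinol centre into the S peroxy centre.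

Step 8
Reactants: 13 (S)-3-hydroperoxy-3-methyl-15-phenylpentadecan-1-ol
Product: 14 (S)-3-[(2-methoxypropan-2-yl)peroxy]-3-methyl-15-phenylpentadecan-1-ol
Conditions: 2-methoxypropene (1.05 equiv), PPTS (2 mol %), CH2Cl2, −40 → −20 °C
Reagents that add atoms: 2-methoxypropene, COC(C)=C
Why: Acid-catalysed addition of the hydroperoxide O–H to the enol ether (peroxyketal formation); the more acidic, α-effect hydroperoxide should be ketalized before the primary alcohol at low temperature with one equivalent of reagent, and the ketal makes the peroxide inert to base in steps 9 and 10.

Step 9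
Reactants: 14 (S)-3-[(2-methoxypropan-2-yl)peroxy]-3-methyl-15-phenylpentadecan-1-ol
Product: 15 (S)-3-[(2-methoxypropan-2-yl)peroxy]-3-methyl-15-phenylpentadecanal
Conditions: Dess–Martin periodinane (1.3 equiv), NaHCO3 (5 equiv), CH2Cl2, 0 °C → rt
Reagents that add atoms: none
Why: Dess–Martin oxidation of a primary alcohol under buffered, metal-free conditions that leave the peroxyketal and the O–O bond alone; the aldehyde is used at once.

Step 10
Reactants: 15 (S)-3-[(2-methoxypropan-2-yl)peroxy]-3-methyl-15-phenylpentadecanal
Product: 16 (S)-4-[(2-methoxypropan-2-yl)peroxy]-4-methyl-16-phenylhexadec-1-yne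
Conditions: MeC(O)C(N2)P(O)(OMe)2 (1.5 equiv), NaOMe (1.5 equiv), THF/MeOH, −78 → −10 °C
Reagents that add atoms: dimethyl (1-diazo-2-oxopropyl)phosphonate, COP(=O)(OC)C(=[N+]=[N-])C(C)=O
Why: Seyferth–Gilbert homologation with the Ohira–Bestmann reagent: the diazomethylphosphonate anion adds to the aldehyde, and loss of dimethyl phosphate and N2 gives an alkylidene carbene that rearranges to the terminal alkyne; the low temperature keeps enolization of the β-peroxy aldehyde, and with it β-elimination of the peroxide, slow.

Step 11
Reactants: 16 (S)-4-[(2-methoxypropan-2-yl)peroxy]-4-methyl-16-phenylhexadec-1-yne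
Product: 17 (S)-4-hydroperoxy-4-methyl-16-phenylhexadec-1-yne
Conditions: AcOH/THF/H2O (4:2:1), rt
Reagents that add atoms: none
Why: Mild acid hydrolysis of the mixed peroxyketal; the terminal alkyne and the tertiary C–OO bond are inert to dilute acetic acid.

Step 12
Reactants: 17 (S)-4-hydroperoxy-4-methyl-16-phenylhexadec-1-yne; 18 methyl propiolate
Product: 19 methyl (E)-3-{[(S)-4-methyl-16-phenylhexadec-1-yn-4-yl]peroxy}acrylate
Conditions: 18 (1.3 equiv), N-methylmorpholine (0.2 equiv), CH2Cl2, 0 °C → rt
Reagents that add atoms: none
Why: Amine-catalysed conjugate addition of the hydroperoxide to the propiolate, the peroxide counterpart of β-alkoxyacrylate formation; the addition–elimination pathway through the ammonium acrylate gives the E isomer, and the tertiary hydroperoxide has no α-hydrogen for Kornblum–DeLaMare cleavage.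

Step 13
Reactants: 19 methyl (E)-3-{[(S)-4-methyl-16-phenylhexadec-1-yn-4-yl]peroxy}acrylate
Product: 20 methyl (E)-3-{[(S)-2-acetoxy-4-methyl-16-phenylhexadec-1-en-4-yl]peroxy}acrylate
Conditions: AcOH (5 equiv), Ph3PAuCl (3 mol %), AgOTf (3 mol %), toluene, 40 °C, dark
Reagents that add atoms: acetic acid, CC(O)=O
Why: Gold-catalysed Markovnikov addition of a carboxylic acid to a terminal alkyne: π-activation by cationic monovalent gold, anti attack of acetic acid at the internal carbon and protodeauration give only the 2-acetoxy-1-alkene, with no enolate chemistry next to the peroxide; the electron-poor peroxyacrylate should not compete for the π-acid.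

Step 14
Reactants: 20 methyl (E)-3-{[(S)-2-acetoxy-4-methyl-16-phenylhexadec-1-en-4-yl]peroxy}acrylate
Product: 21 methyl 2-[(3R,4R,6S)-4-acetoxy-4,6-dimethyl-6-(12-phenyldodecyl)-1,2-dioxan-3-yl]acetate
Conditions: Fe(acac)3 (0.3 equiv), PhSiH3 (2.5 equiv), EtOH/THF 4:1 (0.02 M), 20 → 35 °C, Ar
Reagents that add atoms: none
Why: Proposed new method: an iron hydride generated from Fe(acac)3 and PhSiH3 should transfer a hydrogen atom to the terminal CH2 of the electron-rich enol acetate, creating the C4 methyl group and a nucleophilic tertiary α-acetoxy radical at C4. This radical is polarity-matched to the acrylate carbon that bears the peroxy oxygen and should add to it in a 6-exo-trig closure that forms C3–C4 and the 1,2-dioxane ring. The ester-stabilized C2 radical is then reduced by divalent iron to the enolate and protonated by ethanol, which returns trivalent iron and should outrun the 3-exo attack on the neighbouring O–O bond that would give an epoxide. The closest known reaction types are radical cyclizations onto β-alkoxyacrylates that give cyclic ethers and iron-hydride reductive couplings of enol-type donor alkenes with acrylates; neither has been shown with a peroxide in the tether. C3 and C4 are set together in a chair-like transition state with the acrylate arm pseudo-equatorial and the smaller acetoxy group pseudo-axial at C4, so acetate and arm become cis. The existing C6 centre carries methyl and n-alkyl groups of similar size and should exert little bias, so 21 is expected together with its (3S,4S,6S) isomer, which is removed by chromatography. The step needs hydrogen-atom transfer to the 1,1-disubstituted donor alkene and not to the push–pull acrylate, which the electronic difference between the two alkenes secures, and it needs the O–O bond to survive, for which iron loading and temperature are kept low and the C4 radical is γ to the peroxide oxygen, where it has no fast fragmentation.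

Step 15
Reactants: 21 methyl 2-[(3R,4R,6S)-4-acetoxy-4,6-dimethyl-6-(12-phenyldodecyl)-1,2-dioxan-3-yl]acetate
Product: 23 plakortolide K, via hydroxy ester 22 (not isolated)
Conditions: TsOH·H2O (0.3 equiv), MeOH, 40 °C
Reagents that add atoms: none
Why: Acid-catalysed transesterification: methanolysis of the tertiary acetate by acyl–oxygen cleavage frees the C4 hydroxyl, which is cis to the ester arm and closes the γ-lactone with loss of methanol; no base is used, so the peroxy methine and the C2 hydrogens are not exposed to Kornblum–DeLaMare or β-elimination pathways, and no stereocentre is touched.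

## Compound list

1 | bromobenzene | Brc1ccccc1 | starting material
2 | 1,12-dibromododecane | BrCCCCCCCCCCCCBr | starting material
3 | phenylmagnesium bromide | Br[Mg]c1ccccc1 | intermediate
4 | (12-bromododecyl)benzene | BrCCCCCCCCCCCCc1ccccc1 | intermediate
5 | lithium acetylide–ethylenediamine complex | [Li+].[C-]#C.NCCN | starting material
6 | tetradec-13-yn-1-ylbenzene | C#CCCCCCCCCCCCCc1ccccc1 | intermediate
7 | [(E)-2-methyl-14-phenyltetradec-1-en-1-yl]dimethylalane | C[Al](C)/C=C(\C)CCCCCCCCCCCCc1ccccc1 | intermediate
8 | (E)-3-methyl-15-phenylpentadec-2-en-1-ol | OC/C=C(\C)CCCCCCCCCCCCc1ccccc1 | intermediate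
9 | [(2R,3R)-3-methyl-3-(12-phenyldodecyl)oxiran-2-yl]methanol | OC[C@H]1O[C@]1(C)CCCCCCCCCCCCc2ccccc2 | intermediate
10 | (R)-3-methyl-15-phenylpentadecane-1,3-diol | OCC[C@](C)(O)CCCCCCCCCCCCc1ccccc1 | intermediate
11 | (R)-3-hydroxy-3-methyl-15-phenylpentadecyl 4-methylbenzenesulfonate | Cc1ccc(cc1)S(=O)(=O)OCC[C@](C)(O)CCCCCCCCCCCCc2ccccc2 | intermediate
12 | (R)-2-methyl-2-(12-phenyldodecyl)oxetane | C[C@@]1(CCCCCCCCCCCCc2ccccc2)CCO1 | intermediate
13 | (S)-3-hydroperoxy-3-methyl-15-phenylpentadecan-1-ol | OCC[C@@](C)(OO)CCCCCCCCCCCCc1ccccc1 | intermediate
14 | (S)-3-[(2-methoxypropan-2-yl)peroxy]-3-methyl-15-phenylpentadecan-1-ol | OCC[C@@](C)(OOC(C)(C)OC)CCCCCCCCCCCCc1ccccc1 | intermediate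
15 | (S)-3-[(2-methoxypropan-2-yl)peroxy]-3-methyl-15-phenylpentadecanal | O=CC[C@@](C)(OOC(C)(C)OC)CCCCCCCCCCCCc1ccccc1 | intermediate
16 | (S)-4-[(2-methoxypropan-2-yl)peroxy]-4-methyl-16-phenylhexadec-1-yne | C#CC[C@@](C)(OOC(C)(C)OC)CCCCCCCCCCCCc1ccccc1 | intermediate
17 | (S)-4-hydroperoxy-4-methyl-16-phenylhexadec-1-yne | C#CC[C@@](C)(OO)CCCCCCCCCCCCc1ccccc1 | intermediate
18 | methyl propiolate | COC(=O)C#C | starting material
19 | methyl (E)-3-{[(S)-4-methyl-16-phenylhexadec-1-yn-4-yl]peroxy}acrylate | COC(=O)/C=C/OO[C@@](C)(CCCCCCCCCCCCc1ccccc1)CC#C | intermediate
20 | methyl (E)-3-{[(S)-2-acetoxy-4-methyl-16-phenylhexadec-1-en-4-yl]peroxy}acrylate | COC(=O)/C=C/OO[C@@](C)(CCCCCCCCCCCCc1ccccc1)CC(=C)OC(C)=O | intermediate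
21 | methyl 2-[(3R,4R,6S)-4-acetoxy-4,6-dimethyl-6-(12-phenyldodecyl)-1,2-dioxan-3-yl]acetate | C[C@]1(CCCCCCCCCCCCc2ccccc2)C[C@@](C)(OC(C)=O)[C@@H](CC(=O)OC)OO1 | intermediate
22 | methyl 2-[(3R,4R,6S)-4-hydroxy-4,6-dimethyl-6-(12-phenyldodecyl)-1,2-dioxan-3-yl]acetate | C[C@]1(CCCCCCCCCCCCc2ccccc2)C[C@@](C)(O)[C@@H](CC(=O)OC)OO1 | intermediate
23 | plakortolide K, (3S,4aR,7aR)-3,4a-dimethyl-3-(12-phenyldodecyl)tetrahydro-3H-furo[3,2-c][1,2]dioxin-6(4H)-one | C[C@]1(CCCCCCCCCCCCc2ccccc2)C[C@@]2(C)OC(=O)C[C@H]2OO1 | target

## Step count and least certain steps

Total step count: 15 steps. Longest linear sequence: 15 steps (1 to 23); 2, 5 and 18 enter as purchased materials.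

Step 14 (key step, proposed new method). The most likely failures are:
- one-electron reduction of the O–O bond by divalent iron formed in the cycle;
- intramolecular displacement at peroxide oxygen by the carbon radicals, giving an epoxide from the C2 radical after closure or an oxetane from the C4 radical before it;
- reduction of the C4 radical before it cyclizes;
- poor discrimination between the two chair transition states that differ at C6, so that at best about half of the cyclized material has the wanted relative configuration.

The fallback uses only known reaction types and replaces the radical C3–C4 closure by an ionic C3–O closure. It sets out from aldehyde 15. MeMgBr (THF, −78 °C) should give (4S)-4-[(2-methoxypropan-2-yl)peroxy]-4-methyl-16-phenylhexadecan-2-ol F1, and Dess–Martin oxidation the ketone (S)-4-[(2-methoxypropan-2-yl)peroxy]-4-methyl-16-phenylhexadecan-2-one F2. Vinylmagnesium bromide with CeCl3 (THF, −78 °C) should give the tertiary allylic alcohol (5S)-5-[(2-methoxypropan-2-yl)peroxy]-3,5-dimethyl-17-phenylheptadec-1-en-3-ol F3 as both C3 epimers. Cross-metathesis with methyl acrylate (second-generation Grubbs catalyst, CH2Cl2, 40 °C) should give the γ-hydroxy enoate methyl (2E,6S)-4-hydroxy-6-[(2-methoxypropan-2-yl)peroxy]-4,6-dimethyl-18-phenyloctadec-2-enoate F4. Aqueous acetic acid should then free the hydroperoxide methyl (2E,6S)-6-hydroperoxy-4-hydroxy-4,6-dimethyl-18-phenyloctadec-2-enoate F5. Amine-promoted 6-exo conjugate addition of the hydroperoxide to the enoate (Et2NH, CF3CH2OH, rt), the standard ionic closure of 1,2-dioxane-3-acetates, should give hydroxy ester 22 from the (4R) epimer. The route is rejoined at 22 for lactonization as in step 15; isomers that cannot lactonize are separated.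

Step 13. The gold-activated alkyne may be attacked by the nearby peroxide oxygen (5-endo closure with oxygen transfer and O–O heterolysis) before acetic acid adds, or the catalyst may be consumed by the peroxide. The fallback changes the order and the metal. It sets out from 16. Base-buffered Markovnikov addition of AcOH ([Ru(p-cymene)Cl2]2, P(2-furyl)3, Na2CO3, toluene, 50 °C) should give (S)-4-[(2-methoxypropan-2-yl)peroxy]-4-methyl-16-phenylhexadec-1-en-2-yl acetate F6. AcOH/THF/H2O should then give (S)-4-hydroperoxy-4-methyl-16-phenylhexadec-1-en-2-yl acetate F7, and addition to 18 as in step 12 rejoins the route at 20.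

Step 10. Enolization of the β-peroxy aldehyde by the basic reagent can lead to β-elimination of the peroxide (E1cB) in competition with homologation. The fallback avoids an enolizable aldehyde under lasting basic conditions. It sets out from 15. Stork–Zhao olefination ([Ph3PCH2I]I, NaN(SiMe3)2, THF, −78 °C) should give (S,Z)-1-iodo-4-[(2-methoxypropan-2-yl)peroxy]-4-methyl-16-phenylhexadec-1-ene F8. Anti-dehydroiodination with Bu4NF (DMF, rt → 60 °C) then gives the alkyne and rejoins the route at 16.

Step 8. The primary hydroxyl may be ketalized in competition, and the peroxyketal may undergo acid-induced transketalization by that hydroxyl to a seven-membered 1,2,4-trioxepane. The fallback needs no selectivity between the two O–H groups. It sets out from 13. Et3SiCl and imidazole (DMF) should give triethyl{[(S)-3-methyl-15-phenyl-1-(triethylsilyloxy)pentadecan-3-yl]peroxy}silane F9. Swern conditions ((COCl)2, DMSO, CH2Cl2, −78 → −30 °C; Et3N), which convert a primary triethylsilyl ether directly into the aldehyde, should give (S)-3-methyl-15-phenyl-3-[(triethylsilyl)peroxy]pentadecanal F10. Homologation as in step 10 should give triethyl{[(S)-4-methyl-16-phenylhexadec-1-yn-4-yl]peroxy}silane F11, and HF·pyridine (THF, 0 °C) rejoins the route at 17.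

Step 15. Acyl–oxygen cleavage of the hindered tertiary acetate may be slow, and forcing it may cause ionization at C4 with fragmentation of the ring, or acid-induced rearrangement of the peroxide. The fallback is reductive and sets out from 21. LiBH4 (THF/MeOH, 0 °C → rt), a hydride that spares dialkyl peroxides, should reduce both ester groups to (3R,4R,6S)-3-(2-hydroxyethyl)-4,6-dimethyl-6-(12-phenyldodecyl)-1,2-dioxan-4-ol F12. TEMPO/PhI(OAc)2 (CH2Cl2, rt) then oxidizes the primary alcohol; the aldehyde is captured by the tertiary hydroxyl as the lactol and oxidized on to the lactone, which rejoins the route at 23.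

Step 7. Partial ionization of the activated oxetane to a free tertiary cation would erode configuration at the future C6, and the product alcohol may attack activated oxetane (oligomerization). Loss of configuration here cannot be corrected by the later diastereomer separation, because it leads to the enantiomer of the target. The fallback adds a resolution: it sets out from 19, which is stable, UV-active and has a single stereocentre. Preparative chromatography on a chiral stationary phase restores the enantiomeric purity and returns 19 to the route; it makes no new compound (F0).

## Further compounds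

F1 | step 14 | (4S)-4-[(2-methoxypropan-2-yl)peroxy]-4-methyl-16-phenylhexadecan-2-ol (both C2 epimers) | CC(O)C[C@@](C)(OOC(C)(C)OC)CCCCCCCCCCCCc1ccccc1
F2 | step 14 | (S)-4-[(2-methoxypropan-2-yl)peroxy]-4-methyl-16-phenylhexadecan-2-one | CC(=O)C[C@@](C)(OOC(C)(C)OC)CCCCCCCCCCCCc1ccccc1
F3 | step 14 | (5S)-5-[(2-methoxypropan-2-yl)peroxy]-3,5-dimethyl-17-phenylheptadec-1-en-3-ol (both C3 epimers) | C=CC(C)(O)C[C@@](C)(OOC(C)(C)OC)CCCCCCCCCCCCc1ccccc1
F4 | step 14 | methyl (2E,6S)-4-hydroxy-6-[(2-methoxypropan-2-yl)peroxy]-4,6-dimethyl-18-phenyloctadec-2-enoate (both C4 epimers) | COC(=O)/C=C/C(C)(O)C[C@@](C)(OOC(C)(C)OC)CCCCCCCCCCCCc1ccccc1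
F5 | step 14 | methyl (2E,6S)-6-hydroperoxy-4-hydroxy-4,6-dimethyl-18-phenyloctadec-2-enoate (both C4 epimers) | COC(=O)/C=C/C(C)(O)C[C@@](C)(OO)CCCCCCCCCCCCc1ccccc1
F6 | step 13 | (S)-4-[(2-methoxypropan-2-yl)peroxy]-4-methyl-16-phenylhexadec-1-en-2-yl acetate | CC(=O)OC(=C)C[C@@](C)(OOC(C)(C)OC)CCCCCCCCCCCCc1ccccc1
F7 | step 13 | (S)-4-hydroperoxy-4-methyl-16-phenylhexadec-1-en-2-yl acetate | CC(=O)OC(=C)C[C@@](C)(OO)CCCCCCCCCCCCc1ccccc1
F8 | step 10 | (S,Z)-1-iodo-4-[(2-methoxypropan-2-yl)peroxy]-4-methyl-16-phenylhexadec-1-ene | I/C=C\C[C@@](C)(OOC(C)(C)OC)CCCCCCCCCCCCc1ccccc1
F9 | step 8 | triethyl{[(S)-3-methyl-15-phenyl-1-(triethylsilyloxy)pentadecan-3-yl]peroxy}silane | CC[Si](CC)(CC)OCC[C@@](C)(OO[Si](CC)(CC)CC)CCCCCCCCCCCCc1ccccc1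
F10 | step 8 | (S)-3-methyl-15-phenyl-3-[(triethylsilyl)peroxy]pentadecanal | O=CC[C@@](C)(OO[Si](CC)(CC)CC)CCCCCCCCCCCCc1ccccc1
F11 | step 8 | triethyl{[(S)-4-methyl-16-phenylhexadec-1-yn-4-yl]peroxy}silane | C#CC[C@@](C)(OO[Si](CC)(CC)CC)CCCCCCCCCCCCc1ccccc1
F12 | step 15 | (3R,4R,6S)-3-(2-hydroxyethyl)-4,6-dimethyl-6-(12-phenyldodecyl)-1,2-dioxan-4-ol | C[C@]1(CCCCCCCCCCCCc2ccccc2)C[C@@](C)(O)[C@@H](CCO)OO1
F0 | step 7 | none | none
A1 | alternative 1 | (3R)-3-[(2-methoxy-14-phenyltetradec-3-yn-2-yl)peroxy]-4-methylpent-4-enoic acid (ketal carbon unassigned) | OC(=O)C[C@@H](OOC(C)(OC)C#CCCCCCCCCCCc1ccccc1)C(C)=C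
A2 | alternative 1 | 7,8-didehydroplakortolide K, the C6-alkynyl peroxy lactone | C[C@]1(C#CCCCCCCCCCCc3ccccc3)C[C@@]2(C)OC(=O)C[C@H]2OO1
A3 | alternative 2 | (3R)-3-hydroperoxy-4,6-dimethylidene-18-phenyloctadecanoic acid | OC(=O)C[C@@H](OO)C(=C)CC(=C)CCCCCCCCCCCCc1ccccc1
A4 | alternative 2 | bicyclic bis(acetoxymercuriomethyl) peroxy lactone, configuration as in the SMILES | CC(=O)O[Hg]C[C@]1(CCCCCCCCCCCCc3ccccc3)C[C@@]2(C[Hg]OC(C)=O)OC(=O)C[C@H]2OO1
A5 | alternative 3 | methyl (3E,5E)-4,6-dimethyl-18-phenyloctadeca-3,5-dienoate | COC(=O)C/C=C(\C)/C=C(\C)CCCCCCCCCCCCc1ccccc1
A6 | alternative 3 | methyl 2-[(3R,6S)-4,6-dimethyl-6-(12-phenyldodecyl)-3,6-dihydro-1,2-dioxin-3-yl]acetate (wanted enantiomer of the racemate) | C[C@]1(CCCCCCCCCCCCc3ccccc3)C=C(C)[C@@H](CC(=O)OC)OO1
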